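**Retrosynthetic overview**
- The target comes from a β‑alkylidene lactone fused to the ten‑membered ring. Convex‑face dihydroxylation sets C7 and C8, and an O9→O7 acyl shift then gives the natural lactone. C17 is set just before by kinetic protonation, and C9 by Felkin–Anh reduction of a ketone.
- The ten‑membered ring is closed at C8–C9 by a light‑driven nickel/HAT coupling of the C9 aldehyde C–H with a (Z)‑dienyl bromide.
- The seco compound comes from a three‑component coupling on a carvone‑derived enone (vinyl 1,4‑addition, then aldol with the C2–C8/C17–C19 aldehyde). This sets C10, C1 and C2.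
- The ring A enone comes from (R)‑carvone by methylation (C11), 1,3‑carbonyl transposition and isopropenyl→acetate conversion with retention (C12).
- Ring order: ring A is bought, then the ten‑membered carbocycle is closed, then the γ‑lactone.

Assumption: briarane numbering is used throughout (C1 quaternary, C2–C9 large ring, C10–C14 ring A, C15/C16/C18/C20 methyls, C17/C19 lactone), and β is the face of ring A that carries Me‑15.

**Step 1**
Reactants: 1 (R)-(−)-carvone
Product: 3 (5R,6S)-2,6-dimethyl-5-(prop-1-en-2-yl)cyclohex-2-en-1-one, via lithium dienolate 2 (not isolated)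
Conditions: LiN(iPr)2, THF, −78 °C; MeI, −78 to 0 °C
Reagents that add atoms: iodomethane, CI
Why: Kinetic α'-deprotonation followed by enolate alkylation anti to the neighbouring isopropenyl group sets C11 (Me-20) trans to the bought C12 centre, and the trans isomer is also the one favoured on base equilibration.

**Step 2**
Reactants: 3 (5R,6S)-6-methylcarvone
Product: 4 2,3-epoxide of 3 (oxirane oxygen trans to the isopropenyl group)
Conditions: 30% H2O2, NaOH (cat.), MeOH, 0 °C
Reagents that add atoms: hydrogen peroxide, OO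
Why: Weitz–Scheffer nucleophilic epoxidation touches only the enone alkene, with hydroperoxide adding axially anti to the isopropenyl group; the two new centres are transient.

**Step 3**
Reactants: 4 epoxy ketone
Product: 6 (1R,4R,5R)-2,4-dimethyl-5-(prop-1-en-2-yl)cyclohex-2-en-1-ol, via epoxy hydrazone 5 (not isolated)
Conditions: N2H4·H2O, AcOH (cat.), MeOH, 0 °C to rt
Reagents that add atoms: none
Why: In the Wharton transposition the hydrazone fragments with loss of N2, opens the oxirane and moves the alkene to C1=C10, leaving the oxygen on C14 and C11/C12 untouched.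

**Step 4**
Reactants: 6 allylic alcohol
Product: 7 (4R,5R)-2,4-dimethyl-5-(prop-1-en-2-yl)cyclohex-2-en-1-one
Conditions: MnO2, CH2Cl2, rt
Reagents that add atoms: none
Why: Selective allylic alcohol oxidation completes the 1,3-carbonyl transposition under neutral conditions, so C11 and C12 are not touched.

**Step 5**
Reactants: 7 transposed enone
Product: 10 (4R,5R)-5-acetoxy-2,4-dimethylcyclohex-2-en-1-one, via methoxy hydroperoxide 8 (not isolated), via peroxyacetate 9 (not isolated)
Conditions: O3, CH2Cl2/MeOH, −78 °C; Ac2O, pyridine, DMAP (cat.), 0 to 40 °C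
Reagents that add atoms: ozone, [O-][O+]=O; methanol, CO
Why: The 1,1-disubstituted alkene is ozonised far faster than the enone alkene, and the acylated α-methoxy hydroperoxide undergoes Criegee rearrangement with retention at the migrating C12, which gives the α-acetate; pyridine replaces a stronger amine to avoid β-elimination.

**Step 6**
Reactants: 11 but-2-yn-1-ol; 12 [2-(1,3-dioxolan-2-yl)ethyl]magnesium bromide
Product: 14 (E)-2-chloro-5-(1,3-dioxolan-2-yl)-3-methylpent-2-en-1-ol, via magnesacycle 13 (not isolated)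
Conditions: 12 (2.3 equiv), CuI (10 mol%), THF/Et2O, −10 °C to rt; NCS, −30 °C; H2O
Reagents that add atoms: N-chlorosuccinimide, O=C1CCC(=O)N1Cl
Why: Copper-catalysed anti-carbomagnesiation of the propargylic alkoxide gives the five-membered magnesacycle, and its C–Mg bond is chlorinated with retention, so the tetrasubstituted chloroalkene has C4 cis to C7.

**Step 7**
Reactants: 14 chloro allylic alcohol
Product: 15 (E)-2-chloro-5-(1,3-dioxolan-2-yl)-3-methylpent-2-enal
Conditions: MnO2, CH2Cl2, rt, dark
Reagents that add atoms: none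
Why: Neutral allylic oxidation gives the α-chloroenal without E/Z leakage and leaves the acetal intact.

**Step 8**
Reactants: 15 α-chloroenal
Product: 16 (3E)-1,1-dibromo-3-chloro-6-(1,3-dioxolan-2-yl)-4-methylhexa-1,3-diene
Conditions: CBr4, PPh3, 2,6-lutidine, CH2Cl2, 0 °C
Reagents that add atoms: tetrabromomethane, BrC(Br)(Br)Br
Why: Ramirez dibromo-olefination (first stage of the Corey–Fuchs sequence) works on hindered enals, and the buffer protects the acetal.

**Step 9**
Reactants: 16 dibromodiene
Product: 17 methyl (3Z,5E)-3-bromo-5-chloro-8-(1,3-dioxolan-2-yl)-2,6-dimethylocta-3,5-dienoate (racemic at C17)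
Conditions: Zn, methyl 2-bromopropanoate, THF, 40 °C; then 16, Pd(PPh3)4 (5 mol%), THF, rt
Reagents that add atoms: methyl 2-bromopropanoate, CC(Br)C(=O)OC
Why: This is a trans-selective Negishi monocoupling of a 1,1-dibromoalkene: zerovalent palladium inserts into the less hindered C–Br bond trans to C6, so the remaining bromine sits cis to C6; C17 is deliberately left racemic and is reset in step 17.

**Step 10**
Reactants: 17 acetal ester
Product: 18 methyl (3Z,5E)-3-bromo-5-chloro-2,6-dimethyl-9-oxonona-3,5-dienoate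
Conditions: 1 M HCl, THF, rt
Reagents that add atoms: water, O
Why: Mild acetal hydrolysis frees the C2 aldehyde, and the halodiene and the ester are inert to dilute acid.

**Step 11**
Reactants: 10 enone acetate; 18 aldehyde
Product: 21 keto diacetate (C14 ketone; C1 with β-Me-15 and α-C2 chain; (2S)-OAc; β-vinyl at C10; β-Me-20; α-12-OAc), via magnesium enolate 19 (not isolated), via magnesium aldolate 20 (not isolated)
Conditions: CH2=CHMgBr (1.1 equiv), CuBr·SMe2 (15 mol%), THF, −78 to −40 °C; 18, −78 °C; Ac2O, DMAP, −78 °C to rt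
Reagents that add atoms: vinylmagnesium bromide, C=C[Mg]Br; acetic anhydride, CC(=O)OC(C)=O
Why: Copper-catalysed 1,4-addition occurs axially and anti to the C12 acetoxy group (3,5-trans, hence cis to Me-20) and sets C10; the enolate then adds to 18 anti to the new vinyl group through a closed Zimmerman–Traxler chair (C10 arm pseudo-equatorial, Me-15 pseudo-axial), which gives 1S,2S; acetylation of the aldolate blocks the retro-aldol.

**Step 12**
Reactants: 21 keto diacetate
Product: 22 C14 alcohol (carbinol configuration inconsequential)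
Conditions: NaBH4, CeCl3·7H2O, MeOH, −20 °C
Reagents that add atoms: none
Why: Buffered borohydride reduction takes the only ketone without β-elimination of the C12 acetate, the esters and alkenyl halides survive, and the new centre is destroyed in step 13.

**Step 13**
Reactants: 22 C14 alcohol
Product: 23 cyclohexene (C13=C14) with the C10 vinyl group
Conditions: Burgess reagent, toluene, 70 °C
Reagents that add atoms: none
Why: In the Burgess syn-elimination C1 is quaternary, so only a C13 hydrogen can leave, which gives C13=C14 regiospecifically under neutral conditions.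

**Step 14**
Reactants: 23 vinyl cyclohexene
Product: 24 C9 aldehyde (seco bromo aldehyde)
Conditions: OsO4 (2 mol%), NaIO4, 2,6-lutidine, dioxane/H2O, rt
Reagents that add atoms: sodium periodate, [Na+].[O-]I(=O)(=O)=O
Why: In the Lemieux–Johnson cleavage the monosubstituted vinyl group is osmylated well ahead of the neopentyl C13=C14 alkene (deactivated by the allylic acetate) and the doubly halogenated diene.

**Step 15**
Reactants: 24 seco bromo aldehyde
Product: 25 ten-membered (5E,7Z)-dienone ester (C9 ketone)
Conditions: Ir[dF(CF3)ppy]2(dtbbpy)PF6 (2 mol%), NiBr2(dtbbpy) (20 mol%), quinuclidine (30 mol%), K2CO3, 1,4-dioxane, 1 mM (slow addition), 450 nm LEDs, rt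
Reagents that add atoms: none
Why: Proposed new method: this is an intramolecular, medium-ring version of the nickel/photoredox/hydrogen-atom-transfer aldehyde C–H alkenylation, so far shown only between two separate partners (closest known reaction type: triple-catalytic aldehyde C–H arylation, alkenylation and alkylation with organic bromides); the excited iridium complex oxidises quinuclidine, whose radical cation abstracts the hydridic formyl hydrogen at C9; zerovalent nickel inserts into C8–Br (much faster than into the tetrasubstituted C6–Cl bond) with retention of geometry, the divalent alkenylnickel captures the tethered acyl radical, and reductive elimination from trivalent nickel forms C8–C9 and the ten-membered ring, helped by the two ring-cis alkenes and the trans C2/C9 arms on ring A; no stereocentre is made or touched.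

**Step 16**
Reactants: 25 macrocyclic dienone ester
Product: 27 β-alkylidene O9-lactone (9S; C17 epimer mixture), via hydroxy ester 26 (not isolated)
Conditions: NaBH4, CeCl3·7H2O, MeOH, −78 to 0 °C; PPTS (10 mol%), CH2Cl2, rt
Reagents that add atoms: none
Why: In the Luche 1,2-reduction hydride reaches C9 anti to the C10–C1 bond (Felkin–Anh, which is also the outer face of the ring) and gives the 9S alcohol, which closes onto the C19 ester to a five-membered lactone.

**Step 17**
Reactants: 27 lactone (C17 mixture)
Product: 29 (17R)-β-alkylidene O9-lactone, via lithium dienolate 28 (not isolated)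
Conditions: LiN(SiMe3)2 (1.05 equiv), THF, −78 °C, 10 min; AcOH, THF, −78 °C
Reagents that add atoms: none
Why: In this kinetic deconjugative α-protonation the acid reaches the planar dienolate at C17 from the convex face opposite C10 and the carbocycle, so Me-18 ends cis to C10 (17R) and both epimers converge; the doubly activated C17–H is removed far faster than an acetate α-hydrogen.

**Step 18**
Reactants: 29 (17R)-lactone
Product: 31 CNP0296164.1 (target), via O9-lactone diol 30 (not isolated)
Conditions: OsO4 (5 mol%), NMO, acetone/H2O, 0 °C; DBU (10 mol%), CH2Cl2, rt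
Reagents that add atoms: N-methylmorpholine N-oxide, C[N+]1([O-])CCOCC1; water, O
Why: Upjohn syn-dihydroxylation of the trisubstituted C7=C8 alkene (ahead of the hindered C13=C14 alkene and the chloroalkene) from the convex face anti to C10 and Me-18 sets 7R,8S; the crowded O9-lactone, with C10, C7 and Me-18 all cis, then relaxes by base-catalysed acyl migration to O7, where C6, C9 and Me-18 alternate trans, and this frees 9-OH.

**Compound list**
1 | (R)-(−)-carvone | CC1=CC[C@H](CC1=O)C(C)=C | starting material
2 | lithium cross-conjugated dienolate of carvone | CC1=CC[C@@H](C(C)=C)C=C1O[Li] | intermediate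
3 | (5R,6S)-6-methylcarvone | O=C1C(C)=CC[C@@H](C(C)=C)[C@@H]1C | intermediate
4 | 2,3-epoxide of 3 (oxygen trans to isopropenyl) | O=C1[C@]2(C)O[C@@H]2C[C@@H](C(C)=C)[C@@H]1C | intermediate
5 | hydrazone of 4 | NN=C1[C@]2(C)O[C@@H]2C[C@@H](C(C)=C)[C@@H]1C | intermediate
6 | (1R,4R,5R)-2,4-dimethyl-5-(prop-1-en-2-yl)cyclohex-2-en-1-ol | O[C@@H]1C[C@@H](C(C)=C)[C@H](C)C=C1C | intermediate
7 | (4R,5R)-2,4-dimethyl-5-(prop-1-en-2-yl)cyclohex-2-en-1-one | O=C1C[C@@H](C(C)=C)[C@H](C)C=C1C | intermediate
8 | α-methoxy hydroperoxide from 7 | O=C1C[C@@H](C(C)(OC)OO)[C@H](C)C=C1C | intermediate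
9 | peroxyacetate of 8 | O=C1C[C@@H](C(C)(OC)OOC(C)=O)[C@H](C)C=C1C | intermediate
10 | (4R,5R)-5-acetoxy-2,4-dimethylcyclohex-2-en-1-one | O=C1C[C@@H](OC(C)=O)[C@H](C)C=C1C | intermediate
11 | but-2-yn-1-ol | CC#CCO | starting material
12 | [2-(1,3-dioxolan-2-yl)ethyl]magnesium bromide | Br[Mg]CCC1OCCO1 | starting material
13 | alkenylmagnesium alkoxide (five-membered magnesacycle) | C/C(CCC1OCCO1)=C2/CO[Mg]2 | intermediate
14 | (E)-2-chloro-5-(1,3-dioxolan-2-yl)-3-methylpent-2-en-1-ol | OC/C(Cl)=C(/C)CCC1OCCO1 | intermediate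
15 | (E)-2-chloro-5-(1,3-dioxolan-2-yl)-3-methylpent-2-enal | O=C/C(Cl)=C(/C)CCC1OCCO1 | intermediate
16 | (3E)-1,1-dibromo-3-chloro-6-(1,3-dioxolan-2-yl)-4-methylhexa-1,3-diene | BrC(Br)=C/C(Cl)=C(/C)CCC1OCCO1 | intermediate
17 | methyl (3Z,5E)-3-bromo-5-chloro-8-(1,3-dioxolan-2-yl)-2,6-dimethylocta-3,5-dienoate | COC(=O)C(C)/C(Br)=C/C(Cl)=C(/C)CCC1OCCO1 | intermediate
18 | methyl (3Z,5E)-3-bromo-5-chloro-2,6-dimethyl-9-oxonona-3,5-dienoate | COC(=O)C(C)/C(Br)=C/C(Cl)=C(/C)CCC=O | intermediate
19 | bromomagnesium enolate after vinyl addition | C=C[C@H]1[C@@H](C)[C@H](OC(C)=O)CC(O[Mg]Br)=C1C | intermediate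
20 | bromomagnesium aldolate | Br[Mg]O[C@@H](CC/C(C)=C(/Cl)\C=C(Br)\C(C)C(=O)OC)[C@@]1(C)C(=O)C[C@@H](OC(C)=O)[C@H](C)[C@@H]1C=C | intermediate
21 | keto diacetate | CC(=O)O[C@@H](CC/C(C)=C(/Cl)\C=C(Br)\C(C)C(=O)OC)[C@@]1(C)C(=O)C[C@@H](OC(C)=O)[C@H](C)[C@@H]1C=C | intermediate
22 | C14 alcohol | CC(=O)O[C@@H](CC/C(C)=C(/Cl)\C=C(Br)\C(C)C(=O)OC)[C@@]1(C)C(O)C[C@@H](OC(C)=O)[C@H](C)[C@@H]1C=C | intermediate
23 | C13=C14 cyclohexene with C10 vinyl | CC(=O)O[C@@H](CC/C(C)=C(/Cl)\C=C(Br)\C(C)C(=O)OC)[C@@]1(C)C=C[C@@H](OC(C)=O)[C@H](C)[C@@H]1C=C | intermediate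
24 | seco bromo aldehyde | CC(=O)O[C@@H](CC/C(C)=C(/Cl)\C=C(Br)\C(C)C(=O)OC)[C@@]1(C)C=C[C@@H](OC(C)=O)[C@H](C)[C@@H]1C=O | intermediate
25 | ten-membered dienone ester | CC(=O)O[C@H]1CC/C(C)=C(/Cl)\C=C(\C(C)C(=O)OC)C(=O)[C@H]2[C@@H](C)[C@H](OC(C)=O)C=C[C@@]21C | intermediate
26 | (9S)-hydroxy ester | CC(=O)O[C@H]1CC/C(C)=C(/Cl)\C=C(\C(C)C(=O)OC)[C@@H](O)[C@H]2[C@@H](C)[C@H](OC(C)=O)C=C[C@@]21C | intermediate
27 | β-alkylidene O9-lactone, C17 mixture | CC(=O)O[C@H]1CC/C(C)=C(/Cl)\C=C3\C(C)C(=O)O[C@H]3[C@H]2[C@@H](C)[C@H](OC(C)=O)C=C[C@@]21C | intermediate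
28 | lithium dienolate of 27 | CC(=O)O[C@H]1CC/C(C)=C(/Cl)\C=C3\C(C)=C(O[Li])O[C@H]3[C@H]2[C@@H](C)[C@H](OC(C)=O)C=C[C@@]21C | intermediate
29 | (17R)-β-alkylidene O9-lactone | CC(=O)O[C@H]1CC/C(C)=C(/Cl)\C=C3\[C@@H](C)C(=O)O[C@H]3[C@H]2[C@@H](C)[C@H](OC(C)=O)C=C[C@@]21C | intermediate
30 | O9-lactone 7,8-diol | CC(=O)O[C@H]1CC/C(C)=C(/Cl)[C@H](O)[C@@]3(O)[C@@H](C)C(=O)O[C@H]3[C@H]2[C@@H](C)[C@H](OC(C)=O)C=C[C@@]21C | intermediate
31 | CNP0296164.1 | CC(=O)O[C@H]1CC/C(C)=C(/Cl)[C@@H]2OC(=O)[C@H](C)[C@@]2(O)[C@@H](O)[C@H]2[C@@H](C)[C@H](OC(C)=O)C=C[C@@]21C | target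

**Totals**
- Total step count: 18.
- Longest linear sequence: 13 steps (steps 1–5 and 11–18). Steps 6–10 are the side branch.

**Three steps most likely to fail**

Step 15 (the new ring closure). The acyl radical may lose CO, oligomers may form, C10 may epimerise next to the aldehyde, or the β,γ‑unsaturated ester may slip into conjugation. The fallback sets out from 24. A classical Nozaki–Hiyama–Kishi ring closure (CrCl2 in excess, NiCl2 catalytic, DMSO/THF, high dilution, cold quench) gives the C9‑epimeric macrocyclic allylic alcohols F1. Dess–Martin periodinane oxidises both epimers to the dienone, so the route is rejoined at 25.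

Step 11 (one‑pot 1,4‑addition and aldol to a quaternary centre). The hindered enolate may simply deprotonate 18, or the aldolate may revert. The fallback sets out from 10. (CH2=CH)2CuLi with Me3SiCl gives the isolable trimethylsilyl enol ether F2. A TiCl4‑mediated Mukaiyama aldol with 18 gives the free C2 aldol F3. Ac2O/DMAP then acetylates it, and the route is rejoined at 21.

Step 17 (kinetic setting of C17). γ‑Protonation to the conjugated butenolide or attack on an acetate may compete. The fallback sets out from 27 and replaces kinetic by thermodynamic control. The C17 mixture is dihydroxylated as in step 18 to the O9‑lactone diol epimer mixture F4. DBU shifts the acyl group to give the target together with its 17‑epimer F5. Prolonged DBU in toluene at 60 °C then equilibrates C17 to the more stable isomer, with Me‑18 trans to C9, and the route is rejoined at 31.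

**Further compounds**
F1 | step 15 | C9-epimeric macrocyclic allylic alcohols | CC(=O)O[C@H]1CC/C(C)=C(/Cl)\C=C(\C(C)C(=O)OC)C(O)[C@H]2[C@@H](C)[C@H](OC(C)=O)C=C[C@@]21C
F2 | step 11 | trimethylsilyl enol ether of the vinyl adduct | C=C[C@H]1[C@@H](C)[C@H](OC(C)=O)CC(O[Si](C)(C)C)=C1C
F3 | step 11 | free C2 aldol (2-hydroxy analogue of 21) | O[C@@H](CC/C(C)=C(/Cl)\C=C(Br)\C(C)C(=O)OC)[C@@]1(C)C(=O)C[C@@H](OC(C)=O)[C@H](C)[C@@H]1C=C
F4 | step 17 | O9-lactone 7,8-diol, C17 epimer mixture | CC(=O)O[C@H]1CC/C(C)=C(/Cl)[C@H](O)[C@@]3(O)C(C)C(=O)O[C@H]3[C@H]2[C@@H](C)[C@H](OC(C)=O)C=C[C@@]21C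
F5 | step 17 | target together with its 17-epimer | CC(=O)O[C@H]1CC/C(C)=C(/Cl)[C@@H]2OC(=O)C(C)[C@@]2(O)[C@@H](O)[C@H]2[C@@H](C)[C@H](OC(C)=O)C=C[C@@]21C
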